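**Retrosynthetic overview**
1. Methylene bridge: cut between the bridge CH2 and ring B. Ring A carries the CH2 as a Mannich base, which loses Me2NH to an α-methylidene trione; the ring B phenol adds to it in an intermolecular Michael reaction.
2. Ring A (the only ring that is built): cut between the hexanoyl-bearing carbon and its neighbouring carbonyl, i.e. an intramolecular Claisen condensation of an acyclic 3,5,7-triketo methyl ester.
3. Triketo ester: cut next to the quaternary carbon, i.e. an intermolecular Claisen condensation of the nonane-2,4-dione dianion with an activated chiral α-methyl-α-prenyl malonic half ester.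
4. Quaternary stereocentre: enantioselective phase-transfer prenylation of a mixed methylmalonate; its two esters are then used in a fixed order, which carries the configuration into the ring.
5. Ring B is aromatic from the start (phloroglucinol, Friedel–Crafts hexanoylation, 4-O-methylation). Ring order: ring B present first, ring A closed in step 9, the two joined in step 13.

Assumption: the (R,R)-enantiomer of the N-spiro ammonium catalyst is taken to give the R malonate 10; if the sense of induction proves opposite, the (S,S)-catalyst is used and nothing else changes. Enolates and salts of numbered compounds are not numbered separately.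

**Route**

Step 1
Reactants: 1 pentane-2,4-dione; 2 1-bromobutane
Product: 3 nonane-2,4-dione
Conditions: LiN(iPr)2 (2.1 equiv), THF, −78 → 0 °C; then 2 (1.0 equiv), 0 °C → rt; 1 M HCl work-up
Reagents that add atoms: none
Why: The 1,3-dianion of the β-diketone is alkylated only at its more basic terminal carbon (γ-alkylation of a diketone dianion), so the chain is extended without C3- or O-alkylation.

Step 2
Reactants: 4 2,2,5-trimethyl-1,3-dioxane-4,6-dione; 5 2-methylpropan-2-ol
Product: 6 3-(tert-butoxy)-2-methyl-3-oxopropanoic acid (racemic)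
Conditions: 5 as solvent, reflux, 12 h; evaporate
Reagents that add atoms: none
Why: Thermal alcoholysis of the activated cyclic acylal (Meldrum's acid ring opening) gives the malonic half ester with loss of acetone.

Step 3
Reactants: 6 3-(tert-butoxy)-2-methyl-3-oxopropanoic acid; 7 bromodiphenylmethane
Product: 8 1-benzhydryl 3-tert-butyl 2-methylpropanedioate (racemic, α-H labile)
Conditions: Et3N (1.2 equiv), MeCN, 50 °C
Reagents that add atoms: none
Why: O-alkylation of the carboxylate by the ionisation-prone benzhydryl bromide (ester formation by nucleophilic substitution) gives the mixed diester.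

Step 4
Reactants: 8 1-benzhydryl 3-tert-butyl 2-methylpropanedioate; 9 1-bromo-3-methylbut-2-ene
Product: 10 1-benzhydryl 3-tert-butyl (2R)-2-methyl-2-(3-methylbut-2-en-1-yl)propanedioate
Conditions: (R,R)-3,4,5-trifluorophenyl-NAS bromide (5 mol %), 9 (5 equiv), 50% aq KOH (5 equiv), toluene, −40 °C, 30 h
Reagents that add atoms: none
Why: Asymmetric phase-transfer alkylation: the chiral ammonium ion pair of the prochiral malonate enolate is prenylated (SN2 at the primary allylic carbon) on one enantiotopic face, which sets the quaternary stereocentre as R, and it has no α-hydrogen to epimerise later.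

Step 5
Reactants: 10 1-benzhydryl 3-tert-butyl (2R)-2-methyl-2-(3-methylbut-2-en-1-yl)propanedioate
Product: 11 (2R)-3-(tert-butoxy)-2-methyl-2-(3-methylbut-2-en-1-yl)-3-oxopropanoic acid
Conditions: 1 M aq KOH (3 equiv), THF–MeOH, rt → 40 °C; Et2O wash; cold 1 M HCl to pH 3
Reagents that add atoms: potassium hydroxide (KOH), [K+].[OH-]
Why: Saponification cleaves only the benzhydryl ester because the tert-butyl ester is shielded against hydroxide, and the acid is freed from diphenylmethanol by acid–base extraction with the stereocentre untouched.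

Step 6
Reactants: 11 (2R)-3-(tert-butoxy)-2-methyl-2-(3-methylbut-2-en-1-yl)-3-oxopropanoic acid
Product: 12 1-tert-butyl 3-methyl (2R)-2-methyl-2-(3-methylbut-2-en-1-yl)propanedioate
Conditions: MeI (1.5 equiv), K2CO3 (1.5 equiv), DMF, rt
Reagents that add atoms: iodomethane, CI
Why: SN2 O-methylation of the carboxylate turns the former benzhydryl carboxyl into the methyl ester that later serves as the ring-closing acceptor.

Step 7
Reactants: 12 1-tert-butyl 3-methyl (2R)-2-methyl-2-(3-methylbut-2-en-1-yl)propanedioate
Product: 14 (2S)-3-methoxy-2-methyl-2-(3-methylbut-2-en-1-yl)-3-oxopropanoic acid, via trimethylsilyl ester 13 (not isolated)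
Conditions: Me3SiOTf (2 equiv), 2,6-lutidine (3 equiv), CH2Cl2, 0 °C → rt; then pH 4 citrate buffer
Reagents that add atoms: none
Why: Silyl-triflate-mediated tert-butyl ester cleavage (loss of isobutene from the O-silylated ester) runs under buffered conditions, so the prenyl alkene is not protonated, the methyl ester stays, and only the CIP descriptor changes.

Step 8
Reactants: 14 (2S)-3-methoxy-2-methyl-2-(3-methylbut-2-en-1-yl)-3-oxopropanoic acid; 3 nonane-2,4-dione
Product: 16 methyl (2S)-2-methyl-2-(3-methylbut-2-en-1-yl)-3,5,7-trioxododecanoate, via acyl imidazolide 15 (not isolated)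
Conditions: 14, 1,1'-carbonyldiimidazole (1.1 equiv), THF, rt, 2 h; separate flask: 3 (3.5 equiv), LiN(iPr)2 (7.2 equiv), THF, −78 → 0 °C; add the solution of 15 at −78 °C, → 0 °C, 2 h; cold 1 M HCl
Reagents that add atoms: none
Why: Intermolecular Claisen condensation: the terminal carbanion of the diketone dianion is acylated by the acyl imidazolide, which is far more electrophilic than the neighbouring methyl ester, so the two malonate carbonyls stay differentiated and the stereocentre is a spectator.

Step 9
Reactants: 16 methyl (2S)-2-methyl-2-(3-methylbut-2-en-1-yl)-3,5,7-trioxododecanoate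
Product: 17 (4S)-2-hexanoyl-3,5-dihydroxy-4-methyl-4-(3-methylbut-2-en-1-yl)cyclohexa-2,5-dien-1-one
Conditions: NaOMe (3 equiv), MeOH, 0 → 50 °C; 1 M HCl
Reagents that add atoms: none
Why: Intramolecular Claisen (Dieckmann-type) condensation: the doubly activated C6 carbanion attacks the methyl ester in the only six-membered mode available and the acyl trione is held as its stable enolate, so the ester carbon ends up next to the hexanoyl-bearing carbon and the malonate stereocentre becomes the 4S ring centre unchanged.

Step 10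
Reactants: 18 benzene-1,3,5-triol; 19 hexanoyl chloride
Product: 20 1-(2,4,6-trihydroxyphenyl)hexan-1-one
Conditions: AlCl3 (4 equiv), PhNO2–CH2Cl2, 0 → 60 °C; ice/HCl
Reagents that add atoms: none
Why: Friedel–Crafts C-acylation of the electron-rich triol stops at the mono-ketone because the chelated acyl group deactivates the ring.

Step 11
Reactants: 20 1-(2,4,6-trihydroxyphenyl)hexan-1-one
Product: 21 1-(2,6-dihydroxy-4-methoxyphenyl)hexan-1-one
Conditions: Me2SO4 (1.0 equiv), K2CO3 (1.0 equiv), acetone, rt; chromatography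
Reagents that add atoms: dimethyl sulfate, COS(=O)(=O)OC
Why: Williamson O-methylation with one equivalent goes to the 4-OH, the most acidic hydroxyl and the only one not hydrogen-bonded to the ketone, leaving the two chelated ortho hydroxyls free.

Step 12
Reactants: 17 (4S)-2-hexanoyl-3,5-dihydroxy-4-methyl-4-(3-methylbut-2-en-1-yl)cyclohexa-2,5-dien-1-one
Product: 22 (4S)-6-[(dimethylamino)methyl]-2-hexanoyl-3,5-dihydroxy-4-methyl-4-(3-methylbut-2-en-1-yl)cyclohexa-2,5-dien-1-one (obtained as the inner salt, used crude)
Conditions: Eschenmoser's salt (1.05 equiv), Et3N (1.05 equiv), CH2Cl2, 0 °C → rt, 1 h; water wash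
Reagents that add atoms: N,N-dimethylmethyleneiminium iodide (Eschenmoser's salt), C=[N+](C)C.[I-]
Why: Mannich reaction: the enolate of the vinylogous acid attacks the preformed iminium ion at its only unsubstituted ring carbon, and the quaternary stereocentre is untouched.

Step 13
Reactants: 22 (4S)-6-[(dimethylamino)methyl]-2-hexanoyl-3,5-dihydroxy-4-methyl-4-(3-methylbut-2-en-1-yl)cyclohexa-2,5-dien-1-one; 21 1-(2,6-dihydroxy-4-methoxyphenyl)hexan-1-one
Product: 24 (4S)-2-hexanoyl-6-[(3-hexanoyl-2,4-dihydroxy-6-methoxyphenyl)methyl]-3,5-dihydroxy-4-methyl-4-(3-methylbut-2-en-1-yl)cyclohexa-2,5-dien-1-one, via methylidene trione 23 (not isolated)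
Conditions: 21 (3 equiv, excess recovered), 1,4-dioxane, 90 °C, N2 stream, 3 h; 1 M HCl wash; chromatography
Reagents that add atoms: none
Why: On heating the Mannich base loses dimethylamine (retro-aza-Michael) to the α-methylidene trione, which is captured in an intermolecular Michael (Friedel–Crafts-type conjugate) addition by a ring carbon of the phenol in excess, either free position of the symmetric ring B giving the same product and no stereocentre being formed or touched.

**Compound list**
1 | pentane-2,4-dione | CC(=O)CC(C)=O | starting material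
2 | 1-bromobutane | CCCCBr | starting material
3 | nonane-2,4-dione | CC(=O)CC(=O)CCCCC | intermediate
4 | 2,2,5-trimethyl-1,3-dioxane-4,6-dione | CC1C(=O)OC(C)(C)OC1=O | starting material
5 | 2-methylpropan-2-ol | CC(C)(C)O | starting material
6 | 3-(tert-butoxy)-2-methyl-3-oxopropanoic acid (racemic) | CC(C(=O)O)C(=O)OC(C)(C)C | intermediate
7 | bromodiphenylmethane | BrC(c1ccccc1)c1ccccc1 | starting material
8 | 1-benzhydryl 3-tert-butyl 2-methylpropanedioate (racemic) | CC(C(=O)OC(c1ccccc1)c1ccccc1)C(=O)OC(C)(C)C | intermediate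
9 | 1-bromo-3-methylbut-2-ene | CC(C)=CCBr | starting material
10 | 1-benzhydryl 3-tert-butyl (2R)-2-methyl-2-(3-methylbut-2-en-1-yl)propanedioate | O=C(OC(c1ccccc1)c1ccccc1)[C@@](C)(CC=C(C)C)C(=O)OC(C)(C)C | intermediate
11 | (2R)-3-(tert-butoxy)-2-methyl-2-(3-methylbut-2-en-1-yl)-3-oxopropanoic acid | OC(=O)[C@@](C)(CC=C(C)C)C(=O)OC(C)(C)C | intermediate
12 | 1-tert-butyl 3-methyl (2R)-2-methyl-2-(3-methylbut-2-en-1-yl)propanedioate | COC(=O)[C@@](C)(CC=C(C)C)C(=O)OC(C)(C)C | intermediate
13 | 1-methyl 3-trimethylsilyl (2R)-2-methyl-2-(3-methylbut-2-en-1-yl)propanedioate | COC(=O)[C@@](C)(CC=C(C)C)C(=O)O[Si](C)(C)C | intermediate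
14 | (2S)-3-methoxy-2-methyl-2-(3-methylbut-2-en-1-yl)-3-oxopropanoic acid | COC(=O)[C@@](C)(CC=C(C)C)C(O)=O | intermediate
15 | methyl (2S)-2-(1H-imidazole-1-carbonyl)-2,5-dimethylhex-4-enoate | COC(=O)[C@@](C)(CC=C(C)C)C(=O)n1ccnc1 | intermediate
16 | methyl (2S)-2-methyl-2-(3-methylbut-2-en-1-yl)-3,5,7-trioxododecanoate | COC(=O)[C@@](C)(CC=C(C)C)C(=O)CC(=O)CC(=O)CCCCC | intermediate
17 | (4S)-2-hexanoyl-3,5-dihydroxy-4-methyl-4-(3-methylbut-2-en-1-yl)cyclohexa-2,5-dien-1-one | CCCCCC(=O)C1=C(O)[C@@](C)(CC=C(C)C)C(O)=CC1=O | intermediate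
18 | benzene-1,3,5-triol (phloroglucinol) | Oc1cc(O)cc(O)c1 | starting material
19 | hexanoyl chloride | CCCCCC(Cl)=O | starting material
20 | 1-(2,4,6-trihydroxyphenyl)hexan-1-one | CCCCCC(=O)c1c(O)cc(O)cc1O | intermediate
21 | 1-(2,6-dihydroxy-4-methoxyphenyl)hexan-1-one | CCCCCC(=O)c1c(O)cc(OC)cc1O | intermediate
22 | (4S)-6-[(dimethylamino)methyl]-2-hexanoyl-3,5-dihydroxy-4-methyl-4-(3-methylbut-2-en-1-yl)cyclohexa-2,5-dien-1-one | CCCCCC(=O)C1=C(O)[C@@](C)(CC=C(C)C)C(O)=C(CN(C)C)C1=O | intermediate
23 | (4R)-2-hexanoyl-3-hydroxy-4-methyl-6-methylidene-4-(3-methylbut-2-en-1-yl)cyclohex-2-ene-1,5-dione | CCCCCC(=O)C1=C(O)[C@@](C)(CC=C(C)C)C(=O)C(=C)C1=O | intermediate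
24 | (4S)-2-hexanoyl-6-[(3-hexanoyl-2,4-dihydroxy-6-methoxyphenyl)methyl]-3,5-dihydroxy-4-methyl-4-(3-methylbut-2-en-1-yl)cyclohexa-2,5-dien-1-one (CNP0108719.1) | CCCCCC(=O)C1=C(O)[C@@](C)(CC=C(C)C)C(O)=C(Cc2c(OC)cc(O)c(C(=O)CCCCC)c2O)C1=O | target

**Count**
Total steps: 13. Longest linear sequence: 10 steps (steps 2–9, 12, 13); step 1 and steps 10–11 are side branches.

**Three steps most likely to fail**

Step 4 (enantioselectivity or sense of the phase-transfer prenylation). The fallback sets out from 8 and replaces asymmetric catalysis by resolution. Compound 8 is alkylated with 9 without a chiral catalyst (NaH, THF, 0 °C → rt) to the racemic 1-benzhydryl 3-tert-butyl 2-methyl-2-(3-methylbut-2-en-1-yl)propanedioate F1. F1 is separated by preparative supercritical-fluid chromatography on a polysaccharide carbamate phase (CO2/iPrOH). The R enantiomer is 10, where the route is rejoined, and the unwanted S enantiomer F2 is set aside. This also cures a wrong sense or a low ee.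

Step 8 (acylation of a strongly basic dianion by a hindered acyl imidazolide; low conversion, or partial attack at the methyl ester, would erode yield or ee). The fallback sets out from 14 and 3 and swaps the basic dianion for a neutral silyl dienol ether.
- Acid 14 is converted with 1-chloro-N,N,2-trimethylprop-1-en-1-amine (CH2Cl2, 0 °C) into methyl (2R)-2-(chlorocarbonyl)-2,5-dimethylhex-4-enoate F3.
- Diketone 3 is converted through its dianion (LiN(iPr)2 2.1 equiv, then Me3SiCl 2.2 equiv, THF, −78 °C) into (3Z)-2,4-bis(trimethylsilyloxy)nona-1,3-diene F4.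
- F3 and F4 are combined in CH2Cl2 (−78 → 20 °C, Me3SiOTf 10 mol % if needed). The terminal diene carbon is acylated (Mukaiyama-type vinylogous acylation) to methyl (2S)-2-methyl-2-(3-methylbut-2-en-1-yl)-3,5-dioxo-7-(trimethylsilyloxy)dodec-6-enoate F5, which is not isolated.
- Work-up with 1 M HCl hydrolyses F5 to 16, where the route is rejoined.

Step 13 (the methylidene trione may dimerise, or 21 may be alkylated twice). The fallback sets out from 21 and 17 and reverses the roles of the two rings. Phenol 21 is aminomethylated once (Eschenmoser's salt 1.0 equiv, Et3N, CH2Cl2, 0 °C; mono-adduct separated from bis-adduct) to 1-{3-[(dimethylamino)methyl]-2,6-dihydroxy-4-methoxyphenyl}hexan-1-one F6. Heating F6 with 17 (1.2 equiv) in 1,4-dioxane at 90 °C expels dimethylamine to give 2-hexanoyl-3-hydroxy-5-methoxy-6-methylidenecyclohexa-2,4-dien-1-one F7 (an ortho-quinone methide, not isolated). F7 is captured in a Michael addition by the single nucleophilic ring carbon of 17 and gives 24 directly.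

**Further compounds**
F1 | step 4 | racemic 1-benzhydryl 3-tert-butyl 2-methyl-2-(3-methylbut-2-en-1-yl)propanedioate | O=C(OC(c1ccccc1)c1ccccc1)C(C)(CC=C(C)C)C(=O)OC(C)(C)C
F2 | step 4 | 1-benzhydryl 3-tert-butyl (2S)-2-methyl-2-(3-methylbut-2-en-1-yl)propanedioate | O=C(OC(c1ccccc1)c1ccccc1)[C@](C)(CC=C(C)C)C(=O)OC(C)(C)C
F3 | step 8 | methyl (2R)-2-(chlorocarbonyl)-2,5-dimethylhex-4-enoate | COC(=O)[C@@](C)(CC=C(C)C)C(Cl)=O
F4 | step 8 | (3Z)-2,4-bis(trimethylsilyloxy)nona-1,3-diene | C=C(O[Si](C)(C)C)/C=C(\O[Si](C)(C)C)CCCCC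
F5 | step 8 | methyl (2S,6Z)-2-methyl-2-(3-methylbut-2-en-1-yl)-3,5-dioxo-7-(trimethylsilyloxy)dodec-6-enoate | COC(=O)[C@@](C)(CC=C(C)C)C(=O)CC(=O)/C=C(\O[Si](C)(C)C)CCCCC
F6 | step 13 | 1-{3-[(dimethylamino)methyl]-2,6-dihydroxy-4-methoxyphenyl}hexan-1-one | CCCCCC(=O)c1c(O)cc(OC)c(CN(C)C)c1O
F7 | step 13 | 2-hexanoyl-3-hydroxy-5-methoxy-6-methylidenecyclohexa-2,4-dien-1-one | CCCCCC(=O)C1=C(O)C=C(OC)C(=C)C1=O
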